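**Retrosynthetic overview**

1. Target 23 (ring numbering: C1 quaternary oxirane carbon, C2 ketone, C3 heptenyl carbon, C4 hydroxymethyl carbon, C5 carbinol, C6 oxirane CH) ⇐ global acidolysis and C2 oxidation of dienol 21.
2. 21 ⇐ tandem ring-closing enyne metathesis/cross-metathesis of acyclic epoxy enyne 18 with hept-1-ene: the carbocycle (C3=C4) and the (E)-heptenyl diene are made together, last.
3. 18 ⇐ ethynyl addition to epoxy aldehyde 16 ⇐ hydroxyl-directed, allylic 1,3-strain-controlled epoxidation of acyclic (Z)-enediol 13. This gives the trans C5–OH/oxirane (threo) array directly; epoxidation of a ring allylic alcohol would give cis.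
4. 13 ⇐ butenolide 11 (the ring locks the Z trisubstituted olefin) ⇐ Stille allylation of stannyl butenolide 7 with bromide 10 ⇐ hydrostannation of γ-hydroxy ynoate 5 ⇐ asymmetric alkynylation of enal 3 (the only external source of chirality).
5. Ring order: butenolide (temporary, opened in step 8) → oxirane (step 9) → cyclohexene (step 13).

Assumption: the (S,S) antipode of ProPhenol is taken to give the 4S alcohol 5; the sense is confirmed by Mosher ester analysis and the (R,R) ligand is used instead if it is reversed.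

Abbreviations: TBSO = tert-butyl(dimethyl)silyloxy; TESO = triethylsilyloxy.

**Route**

Step 1
Reactants: 1 2-methylidenepropane-1,3-diol
Product: 2 2-(TBSO-methyl)prop-2-en-1-ol
Conditions: NaH (1.0 equiv), THF, 0 °C; TBSCl (1.0 equiv), 0 °C → rt
Reagents that add atoms: tert-butyl(chloro)dimethylsilane (TBSCl), CC(C)(C)[Si](C)(C)Cl
Why: O-silylation of the poorly soluble monosodium alkoxide of a symmetrical diol stops cleanly at the mono-ether; no stereocentre is involved.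

Step 2
Reactants: 2 2-(TBSO-methyl)prop-2-en-1-ol
Product: 3 2-(TBSO-methyl)prop-2-enal
Conditions: MnO2 (15 equiv), CH2Cl2, rt
Reagents that add atoms: none
Why: Allylic alcohol oxidation with activated MnO2 gives the non-enolisable enal without touching the silyl ether.

Step 3
Reactants: 3 2-(TBSO-methyl)prop-2-enal; 4 methyl prop-2-ynoate
Product: 5 methyl (4S)-4-hydroxy-5-(TBSO-methyl)hex-5-en-2-ynoate
Conditions: (S,S)-ProPhenol (20 mol%), Ph3P=O (40 mol%), Me2Zn (3 equiv), 4 (3 equiv), toluene, 0–4 °C; aq NH4Cl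
Reagents that add atoms: none
Why: Trost Zn/ProPhenol asymmetric alkynylation of a non-enolisable α,β-unsaturated aldehyde, in which the chiral zinc alkoxide complex delivers the zinc acetylide to one aldehyde face and so sets the single reagent-controlled stereocentre (4S, the future C5).

Step 4
Reactants: 5 methyl (4S)-4-hydroxy-5-(TBSO-methyl)hex-5-en-2-ynoate
Product: 7 (5S)-5-(3-TBSO-prop-1-en-2-yl)-3-(tributylstannyl)furan-2(5H)-one, via stannyl hydroxy enoate 6 (not isolated)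
Conditions: Bu3SnH (1.15 equiv), Pd(PPh3)4 (2 mol%), THF, 0 °C → rt; then SiO2, CH2Cl2, rt
Reagents that add atoms: tributyltin hydride, CCCC[SnH](CCCC)CCCC
Why: Pd-catalysed syn-hydrostannation of an ynoate places tin α to the ester and H at the β-carbon, so the ester and carbinol end up cis and lactonise to the butenolide, which fixes the olefin geometry; the C–O stereocentre is untouched.

Step 5
Reactants: 8 (2E)-2-methylbut-2-enoic acid (tiglic acid)
Product: 9 tert-butyl (2E)-2-methylbut-2-enoate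
Conditions: 2-methylpropene (excess), H2SO4 (cat.), CH2Cl2, sealed vessel, rt
Reagents that add atoms: 2-methylpropene, CC(C)=C
Why: Acid-catalysed addition of the carboxylic acid to isobutene (capture of the tert-butyl cation) gives the tert-butyl ester without touching the E olefin.

Step 6
Reactants: 9 tert-butyl (2E)-2-methylbut-2-enoate
Product: 10 tert-butyl (2E)-4-bromo-2-methylbut-2-enoate
Conditions: NBS (1.05 equiv), AIBN (5 mol%), PhCF3, 80 °C; fractional distillation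
Reagents that add atoms: N-bromosuccinimide, O=C1CCC(=O)N1Br
Why: Wohl–Ziegler allylic bromination at the γ-methyl through the delocalised allyl radical keeps the E olefin; the minor 2-bromomethyl regioisomer is removed by distillation.

Step 7
Reactants: 7 (5S)-5-(3-TBSO-prop-1-en-2-yl)-3-(tributylstannyl)furan-2(5H)-one; 10 tert-butyl (2E)-4-bromo-2-methylbut-2-enoate
Product: 11 tert-butyl (2E)-4-[(5S)-5-(3-TBSO-prop-1-en-2-yl)-2-oxo-2,5-dihydrofuran-3-yl]-2-methylbut-2-enoate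
Conditions: Pd2(dba)3 (2.5 mol%), AsPh3 (20 mol%), CuI (10 mol%), NMP, 40 °C
Reagents that add atoms: none
Why: Stille coupling of the vinylstannane with the allylic bromide through a π-allyl palladium species joins at the unhindered CH2 terminus, and the base-free conditions avoid γ-deprotonation of the butenolide, so the stereocentre and both olefin geometries are kept.

Step 8
Reactants: 11 tert-butyl (2E)-4-[(5S)-5-(3-TBSO-prop-1-en-2-yl)-2-oxo-2,5-dihydrofuran-3-yl]-2-methylbut-2-enoate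
Product: 13 tert-butyl (2E,5Z,7S)-9-TBSO-7-hydroxy-5-(hydroxymethyl)-2-methyl-8-methylidenenona-2,5-dienoate, via lactol 12 (not isolated)
Conditions: i-Bu2AlH (1.3 equiv), CH2Cl2, −78 °C; MeOH; then CeCl3·7H2O (1 equiv), NaBH4 (2 equiv), MeOH, −40 → 0 °C; Rochelle salt
Reagents that add atoms: none
Why: 1,2-Reduction of the lactone to the lactol at −78 °C (the tert-butyl enoate is inert there) and Luche reduction of the ring-opened hydroxy enal in the same pot avoid the acid that would aromatise the lactol to a furan; the Z olefin and the carbinol are unchanged.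

Step 9
Reactants: 13 tert-butyl (2E,5Z,7S)-9-TBSO-7-hydroxy-5-(hydroxymethyl)-2-methyl-8-methylidenenona-2,5-dienoate
Product: 14 tert-butyl (2E)-4-[(2R,3S)-3-[(1R)-1-hydroxy-2-(TBSO-methyl)prop-2-en-1-yl]-2-(hydroxymethyl)oxiran-2-yl]-2-methylbut-2-enoate
Conditions: mCPBA (1.05 equiv), NaHCO3 (solid), CH2Cl2, −20 → 0 °C
Reagents that add atoms: 3-chloroperbenzoic acid, OOC(=O)c1cccc(Cl)c1
Why: Henbest hydroxyl-directed peracid epoxidation, in which allylic 1,3-strain from the cis CH2OH holds the carbinol H in the olefin plane so the hydrogen-bonded peracid attacks the face syn to OH (threo), setting both oxirane centres trans to the future C5–OH; the trisubstituted olefin reacts ahead of the 1,1-disubstituted one and the enoate is inert.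

Step 10
Reactants: 14 tert-butyl (2E)-4-[(2R,3S)-3-[(1R)-1-hydroxy-2-(TBSO-methyl)prop-2-en-1-yl]-2-(hydroxymethyl)oxiran-2-yl]-2-methylbut-2-enoate
Product: 15 tert-butyl (2E)-4-[(2R,3S)-3-[(1R)-1-TESO-2-(TBSO-methyl)prop-2-en-1-yl]-2-(TESO-methyl)oxiran-2-yl]-2-methylbut-2-enoate
Conditions: Et3SiCl (2.5 equiv), imidazole (5 equiv), DMAP (5 mol%), DMF, 0 °C → rt
Reagents that add atoms: chlorotriethylsilane, CC[Si](Cl)(CC)CC
Why: Silyl ether formation at both hydroxyls under imidazole/DMAP nucleophilic catalysis leaves the oxirane and all stereocentres untouched.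

Step 11
Reactants: 15 tert-butyl (2E)-4-[(2R,3S)-3-[(1R)-1-TESO-2-(TBSO-methyl)prop-2-en-1-yl]-2-(TESO-methyl)oxiran-2-yl]-2-methylbut-2-enoate
Product: 16 tert-butyl (2E)-4-[(2S,3S)-3-[(1R)-1-TESO-2-(TBSO-methyl)prop-2-en-1-yl]-2-formyloxiran-2-yl]-2-methylbut-2-enoate
Conditions: (COCl)2 (4 equiv), DMSO (8 equiv), CH2Cl2, −78 → −40 °C; Et3N (12 equiv), −78 → 0 °C
Reagents that add atoms: none
Why: Under Swern conditions the chlorosulfonium salt attacks the least hindered primary Si–O–CH2 and oxidises it directly to the aldehyde while the secondary TES and the TBS ethers survive; the α-carbon is quaternary, so it cannot epimerise.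

Step 12
Reactants: 16 tert-butyl (2E)-4-[(2S,3S)-3-[(1R)-1-TESO-2-(TBSO-methyl)prop-2-en-1-yl]-2-formyloxiran-2-yl]-2-methylbut-2-enoate; 17 ethynylmagnesium bromide
Product: 18 tert-butyl (2E)-4-[(2R,3S)-3-[(1R)-1-TESO-2-(TBSO-methyl)prop-2-en-1-yl]-2-(1-hydroxyprop-2-yn-1-yl)oxiran-2-yl]-2-methylbut-2-enoate (both carbinol epimers)
Conditions: 17 (0.5 M in THF, 3 equiv), THF, −78 → −20 °C; aq NH4Cl
Reagents that add atoms: none
Why: Grignard 1,2-addition to the aldehyde (tert-butyl enoate and oxirane are inert at low temperature) gives both carbinol epimers, which is immaterial because this centre becomes the ketone in step 14.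

Step 13
Reactants: 18 tert-butyl (2E)-4-[(2R,3S)-3-[(1R)-1-TESO-2-(TBSO-methyl)prop-2-en-1-yl]-2-(1-hydroxyprop-2-yn-1-yl)oxiran-2-yl]-2-methylbut-2-enoate; 19 hept-1-ene
Product: 21 tert-butyl (2E)-4-[(1R,5R,6S)-3-[(1E)-hept-1-en-1-yl]-2-hydroxy-5-TESO-4-(TBSO-methyl)-7-oxabicyclo[4.1.0]hept-3-en-1-yl]-2-methylbut-2-enoate (both C2 epimers), via ring-closed vinyl diene 20 (not isolated)
Conditions: second-generation Grubbs catalyst (10 mol%, two portions), 19 (8 equiv), CH2Cl2 (0.01 M), 40 °C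
Reagents that add atoms: none
Why: Tandem ring-closing enyne metathesis/cross-metathesis, in which the Ru alkylidene adds to the CH end of the terminal alkyne, the resulting vinylcarbene closes on the 1,1-disubstituted olefin (six-membered ring, preorganised by the cis-oxirane) and the vinyl terminus of 20 then exchanges =CH2 for =CH–C5H11 with excess hept-1-ene, the conjugated olefin equilibrating to E; no stereocentre is touched.

Step 14
Reactants: 21 tert-butyl (2E)-4-[(1R,5R,6S)-3-[(1E)-hept-1-en-1-yl]-2-hydroxy-5-TESO-4-(TBSO-methyl)-7-oxabicyclo[4.1.0]hept-3-en-1-yl]-2-methylbut-2-enoate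
Product: 22 tert-butyl (2E)-4-[(1S,5R,6S)-3-[(1E)-hept-1-en-1-yl]-2-oxo-5-TESO-4-(TBSO-methyl)-7-oxabicyclo[4.1.0]hept-3-en-1-yl]-2-methylbut-2-enoate
Conditions: Dess–Martin periodinane (1.5 equiv), NaHCO3, CH2Cl2, 0 °C → rt
Reagents that add atoms: none
Why: Dess–Martin oxidation of the only free (allylic) alcohol gives the dienone and converges both C2 epimers; buffering protects the oxirane and silyl ethers.

Step 15
Reactants: 22 tert-butyl (2E)-4-[(1S,5R,6S)-3-[(1E)-hept-1-en-1-yl]-2-oxo-5-TESO-4-(TBSO-methyl)-7-oxabicyclo[4.1.0]hept-3-en-1-yl]-2-methylbut-2-enoate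
Product: 23 (2E)-4-[(1S,5R,6S)-3-[(1E)-hept-1-en-1-yl]-5-hydroxy-4-(hydroxymethyl)-2-oxo-7-oxabicyclo[4.1.0]hept-3-en-1-yl]-2-methylbut-2-enoic acid
Conditions: CF3CO2H/CH2Cl2/H2O (10:10:1), 0 °C → rt; then pH 7 phosphate buffer/MeOH, acidify to pH 3
Reagents that add atoms: none
Why: Brønsted-acid solvolysis removes both silyl ethers and the tert-butyl ester (loss of isobutene) in one operation; the oxirane next to the ketone is deactivated toward acid opening, so all three stereocentres are retained.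

**Compound list**

1 | 2-methylidenepropane-1,3-diol | C=C(CO)CO | starting material
2 | 2-(TBSO-methyl)prop-2-en-1-ol | C=C(CO)CO[Si](C)(C)C(C)(C)C | intermediate
3 | 2-(TBSO-methyl)prop-2-enal | C=C(C=O)CO[Si](C)(C)C(C)(C)C | intermediate
4 | methyl prop-2-ynoate | C#CC(=O)OC | starting material
5 | methyl (4S)-4-hydroxy-5-(TBSO-methyl)hex-5-en-2-ynoate | COC(=O)C#C[C@H](O)C(=C)CO[Si](C)(C)C(C)(C)C | intermediate
6 | methyl (2E,4S)-4-hydroxy-5-(TBSO-methyl)-2-(tributylstannyl)hexa-2,5-dienoate (not isolated) | COC(=O)/C(=C\[C@H](O)C(=C)CO[Si](C)(C)C(C)(C)C)[Sn](CCCC)(CCCC)CCCC | intermediate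
7 | (5S)-5-(3-TBSO-prop-1-en-2-yl)-3-(tributylstannyl)furan-2(5H)-one | C=C(CO[Si](C)(C)C(C)(C)C)[C@H]1OC(=O)C([Sn](CCCC)(CCCC)CCCC)=C1 | intermediate
8 | (2E)-2-methylbut-2-enoic acid (tiglic acid) | C/C=C(\C)C(=O)O | starting material
9 | tert-butyl (2E)-2-methylbut-2-enoate | C/C=C(\C)C(=O)OC(C)(C)C | intermediate
10 | tert-butyl (2E)-4-bromo-2-methylbut-2-enoate | BrC/C=C(\C)C(=O)OC(C)(C)C | intermediate
11 | tert-butyl (2E)-4-[(5S)-5-(3-TBSO-prop-1-en-2-yl)-2-oxo-2,5-dihydrofuran-3-yl]-2-methylbut-2-enoate | C=C(CO[Si](C)(C)C(C)(C)C)[C@H]1OC(=O)C(C/C=C(\C)C(=O)OC(C)(C)C)=C1 | intermediate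
12 | tert-butyl (2E)-4-[(5S)-2-hydroxy-5-(3-TBSO-prop-1-en-2-yl)-2,5-dihydrofuran-3-yl]-2-methylbut-2-enoate (lactol, both anomers, not isolated) | C=C(CO[Si](C)(C)C(C)(C)C)[C@H]1OC(O)C(C/C=C(\C)C(=O)OC(C)(C)C)=C1 | intermediate
13 | tert-butyl (2E,5Z,7S)-9-TBSO-7-hydroxy-5-(hydroxymethyl)-2-methyl-8-methylidenenona-2,5-dienoate | C=C(CO[Si](C)(C)C(C)(C)C)[C@@H](O)/C=C(\CO)C/C=C(\C)C(=O)OC(C)(C)C | intermediate
14 | tert-butyl (2E)-4-[(2R,3S)-3-[(1R)-1-hydroxy-2-(TBSO-methyl)prop-2-en-1-yl]-2-(hydroxymethyl)oxiran-2-yl]-2-methylbut-2-enoate | C=C(CO[Si](C)(C)C(C)(C)C)[C@@H](O)[C@@H]1O[C@]1(C/C=C(\C)C(=O)OC(C)(C)C)CO | intermediate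
15 | tert-butyl (2E)-4-[(2R,3S)-3-[(1R)-1-TESO-2-(TBSO-methyl)prop-2-en-1-yl]-2-(TESO-methyl)oxiran-2-yl]-2-methylbut-2-enoate | C=C(CO[Si](C)(C)C(C)(C)C)[C@@H](O[Si](CC)(CC)CC)[C@@H]1O[C@]1(C/C=C(\C)C(=O)OC(C)(C)C)CO[Si](CC)(CC)CC | intermediate
16 | tert-butyl (2E)-4-[(2S,3S)-3-[(1R)-1-TESO-2-(TBSO-methyl)prop-2-en-1-yl]-2-formyloxiran-2-yl]-2-methylbut-2-enoate | C=C(CO[Si](C)(C)C(C)(C)C)[C@@H](O[Si](CC)(CC)CC)[C@@H]1O[C@]1(C/C=C(\C)C(=O)OC(C)(C)C)C=O | intermediate
17 | ethynylmagnesium bromide | C#C[Mg]Br | starting material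
18 | tert-butyl (2E)-4-[(2R,3S)-3-[(1R)-1-TESO-2-(TBSO-methyl)prop-2-en-1-yl]-2-(1-hydroxyprop-2-yn-1-yl)oxiran-2-yl]-2-methylbut-2-enoate (both carbinol epimers) | C=C(CO[Si](C)(C)C(C)(C)C)[C@@H](O[Si](CC)(CC)CC)[C@@H]1O[C@]1(C/C=C(\C)C(=O)OC(C)(C)C)C(O)C#C | intermediate
19 | hept-1-ene | C=CCCCCC | starting material
20 | tert-butyl (2E)-4-[(1R,5R,6S)-3-ethenyl-2-hydroxy-5-TESO-4-(TBSO-methyl)-7-oxabicyclo[4.1.0]hept-3-en-1-yl]-2-methylbut-2-enoate (both C2 epimers, not isolated) | C=CC1=C(CO[Si](C)(C)C(C)(C)C)[C@@H](O[Si](CC)(CC)CC)[C@@H]2O[C@]2(C/C=C(\C)C(=O)OC(C)(C)C)C1O | intermediate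
21 | tert-butyl (2E)-4-[(1R,5R,6S)-3-[(1E)-hept-1-en-1-yl]-2-hydroxy-5-TESO-4-(TBSO-methyl)-7-oxabicyclo[4.1.0]hept-3-en-1-yl]-2-methylbut-2-enoate (both C2 epimers) | CCCCC/C=C/C1=C(CO[Si](C)(C)C(C)(C)C)[C@@H](O[Si](CC)(CC)CC)[C@@H]2O[C@]2(C/C=C(\C)C(=O)OC(C)(C)C)C1O | intermediate
22 | tert-butyl (2E)-4-[(1S,5R,6S)-3-[(1E)-hept-1-en-1-yl]-2-oxo-5-TESO-4-(TBSO-methyl)-7-oxabicyclo[4.1.0]hept-3-en-1-yl]-2-methylbut-2-enoate | CCCCC/C=C/C1=C(CO[Si](C)(C)C(C)(C)C)[C@@H](O[Si](CC)(CC)CC)[C@@H]2O[C@]2(C/C=C(\C)C(=O)OC(C)(C)C)C1=O | intermediate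
23 | (2E)-4-[(1S,5R,6S)-3-[(1E)-hept-1-en-1-yl]-5-hydroxy-4-(hydroxymethyl)-2-oxo-7-oxabicyclo[4.1.0]hept-3-en-1-yl]-2-methylbut-2-enoic acid | CCCCC/C=C/C1=C(CO)[C@@H](O)[C@@H]2O[C@]2(C/C=C(\C)C(=O)O)C1=O | target

**Step count and risks**

Total step count: 15. Longest linear sequence: 13 steps (steps 1–4 and 7–15, from 1).

The three steps most likely to fail:

Step 13 (tandem enyne ring closure/cross-metathesis). The ring olefin is tetrasubstituted and must form on a hindered 1,1-disubstituted alkene, next to a free propargylic alcohol, with hept-1-ene homodimerisation and E/Z control as side issues. The fallback sets out from aldehyde 16 and builds the ring by diene metathesis, attaching the heptenyl group afterwards. Vinylmagnesium bromide (THF, −78 °C) adds to 16 to give tert-butyl (2E)-4-[(2R,3S)-3-[(1R)-1-TESO-2-(TBSO-methyl)prop-2-en-1-yl]-2-(1-hydroxyprop-2-en-1-yl)oxiran-2-yl]-2-methylbut-2-enoate F1. Ring-closing diene metathesis (second-generation Grubbs catalyst, CH2Cl2, 40 °C) then forms only a trisubstituted olefin and gives tert-butyl (2E)-4-[(1R,5R,6S)-2-hydroxy-5-TESO-4-(TBSO-methyl)-7-oxabicyclo[4.1.0]hept-3-en-1-yl]-2-methylbut-2-enoate F2. Dess–Martin oxidation gives tert-butyl (2E)-4-[(1S,5R,6S)-2-oxo-5-TESO-4-(TBSO-methyl)-7-oxabicyclo[4.1.0]hept-3-en-1-yl]-2-methylbut-2-enoate F3. α-Iodination (I2, PhI(OCOCF3)2, pyridine, CH2Cl2) gives tert-butyl (2E)-4-[(1S,5R,6S)-3-iodo-2-oxo-5-TESO-4-(TBSO-methyl)-7-oxabicyclo[4.1.0]hept-3-en-1-yl]-2-methylbut-2-enoate F4. Suzuki coupling with commercial (E)-hept-1-enylboronic acid (PdCl2(PhCN)2, AsPh3, Ag2O, THF/H2O, rt) returns to the route at dienone 22.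

Step 7 (Stille coupling of the electron-poor α-stannyl butenolide with a γ-bromo enoate). Transmetalation may be slow, and the substituted π-allyl palladium species may eliminate or scramble. The fallback sets out from stannane 7 and reverses the coupling polarity. Iododestannylation (I2, CH2Cl2, 0 °C) gives (5S)-3-iodo-5-(3-TBSO-prop-1-en-2-yl)furan-2(5H)-one F5. Stille coupling with allyltributylstannane (Pd2(dba)3, AsPh3, CuI, NMP) gives (5S)-3-(prop-2-en-1-yl)-5-(3-TBSO-prop-1-en-2-yl)furan-2(5H)-one F6. Cross-metathesis of its terminal olefin with tert-butyl methacrylate (second-generation Grubbs catalyst, CH2Cl2, 40 °C) builds the E enoate and returns to the route at butenolide 11.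

Step 15 (one-pot acidic global deprotection). The epoxy dienone with two allylic alcohols may not tolerate the time in CF3CO2H needed to cleave the tert-butyl ester. The fallback sets out from dienone 22 and separates the two tasks under non-protic conditions. HF·pyridine (THF/pyridine, 0 °C) removes both silyl ethers to give tert-butyl (2E)-4-[(1S,5R,6S)-3-[(1E)-hept-1-en-1-yl]-5-hydroxy-4-(hydroxymethyl)-2-oxo-7-oxabicyclo[4.1.0]hept-3-en-1-yl]-2-methylbut-2-enoate F7. TMSOTf/2,6-lutidine (CH2Cl2, 0 °C) converts the tert-butyl ester into the silyl ester and caps both alcohols, giving trimethylsilyl (2E)-4-[(1S,5R,6S)-3-[(1E)-hept-1-en-1-yl]-2-oxo-5-(trimethylsilyloxy)-4-(trimethylsilyloxymethyl)-7-oxabicyclo[4.1.0]hept-3-en-1-yl]-2-methylbut-2-enoate F8. Citric acid in MeOH/H2O then cleaves the trimethylsilyl groups and returns to the route at target 23.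

**Further compounds**

F1 | step 13 | tert-butyl (2E)-4-[(2R,3S)-3-[(1R)-1-TESO-2-(TBSO-methyl)prop-2-en-1-yl]-2-(1-hydroxyprop-2-en-1-yl)oxiran-2-yl]-2-methylbut-2-enoate (both carbinol epimers) | C=C(CO[Si](C)(C)C(C)(C)C)[C@@H](O[Si](CC)(CC)CC)[C@@H]1O[C@]1(C/C=C(\C)C(=O)OC(C)(C)C)C(O)C=C
F2 | step 13 | tert-butyl (2E)-4-[(1R,5R,6S)-2-hydroxy-5-TESO-4-(TBSO-methyl)-7-oxabicyclo[4.1.0]hept-3-en-1-yl]-2-methylbut-2-enoate (both C2 epimers) | C1=C(CO[Si](C)(C)C(C)(C)C)[C@@H](O[Si](CC)(CC)CC)[C@@H]2O[C@]2(C/C=C(\C)C(=O)OC(C)(C)C)C1O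
F3 | step 13 | tert-butyl (2E)-4-[(1S,5R,6S)-2-oxo-5-TESO-4-(TBSO-methyl)-7-oxabicyclo[4.1.0]hept-3-en-1-yl]-2-methylbut-2-enoate | C1=C(CO[Si](C)(C)C(C)(C)C)[C@@H](O[Si](CC)(CC)CC)[C@@H]2O[C@]2(C/C=C(\C)C(=O)OC(C)(C)C)C1=O
F4 | step 13 | tert-butyl (2E)-4-[(1S,5R,6S)-3-iodo-2-oxo-5-TESO-4-(TBSO-methyl)-7-oxabicyclo[4.1.0]hept-3-en-1-yl]-2-methylbut-2-enoate | IC1=C(CO[Si](C)(C)C(C)(C)C)[C@@H](O[Si](CC)(CC)CC)[C@@H]2O[C@]2(C/C=C(\C)C(=O)OC(C)(C)C)C1=O
F5 | step 7 | (5S)-3-iodo-5-(3-TBSO-prop-1-en-2-yl)furan-2(5H)-one | C=C(CO[Si](C)(C)C(C)(C)C)[C@H]1OC(=O)C(I)=C1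
F6 | step 7 | (5S)-3-(prop-2-en-1-yl)-5-(3-TBSO-prop-1-en-2-yl)furan-2(5H)-one | C=C(CO[Si](C)(C)C(C)(C)C)[C@H]1OC(=O)C(CC=C)=C1
F7 | step 15 | tert-butyl (2E)-4-[(1S,5R,6S)-3-[(1E)-hept-1-en-1-yl]-5-hydroxy-4-(hydroxymethyl)-2-oxo-7-oxabicyclo[4.1.0]hept-3-en-1-yl]-2-methylbut-2-enoate | CCCCC/C=C/C1=C(CO)[C@@H](O)[C@@H]2O[C@]2(C/C=C(\C)C(=O)OC(C)(C)C)C1=O
F8 | step 15 | trimethylsilyl (2E)-4-[(1S,5R,6S)-3-[(1E)-hept-1-en-1-yl]-2-oxo-5-(trimethylsilyloxy)-4-(trimethylsilyloxymethyl)-7-oxabicyclo[4.1.0]hept-3-en-1-yl]-2-methylbut-2-enoate | CCCCC/C=C/C1=C(CO[Si](C)(C)C)[C@@H](O[Si](C)(C)C)[C@@H]2O[C@]2(C/C=C(\C)C(=O)O[Si](C)(C)C)C1=O
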